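## Structural features

- The target is a linear chain of six benzene rings (A to F) joined by five diaryl ether oxygens. It carries fourteen free phenolic hydroxyls and has no stereocentre, so no stereocentres stand next to each other and none has to be set.
- Ring A is a 2,4,6-trihydroxyphenyl group, rings B to E are 2,6-dihydroxy-1,4-phenylenedioxy units, and ring F is a 3,4,5-trihydroxyphenyl group.
- Every ether oxygen sits on a carbon flanked by two hydroxyls in the ring nearer to A, and on a carbon flanked by two hydrogens in the ring nearer to F.
- The free polyphenol is the fragile part: the 1,2,3-trioxygenated rings, above all ring F, oxidise readily in air and base, so the hydroxyls are best unveiled in the last step under acidic, oxygen-free conditions.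
- The real difficulty is making five doubly ortho-substituted, electron-rich diaryl ether bonds with a defined chain length while keeping fourteen oxygens uniformly masked.
- The key step exploits ring F. Its C3, C4 and C5 bear adjacent oxygens and C1, para to C4, bears the ether oxygen. C5, C4 and C3 map onto the carbonyl carbon and the two alkoxy carbons of a squarate-derived cyclobutenone, C2 onto its CHCl carbon, and C1 and C6 onto the two carbons of a 1-aryloxyvinyl group.
- Ring F can therefore be built around the ring E oxygen by forming the C1–C2 and C5–C6 bonds.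

## Logic of the disconnections

**22 to 21.** The eleven O–CH3 bonds and two O–CH(CH3)2 bonds are cut in one operation. All aryl oxygens are carried as simple alkyl ethers that survive copper, lithium, tin and palladium chemistry. The forward step must cleave thirteen alkyl ethers without touching five diaryl ethers and must deliver the polyphenol without exposure to base and air.

**21 to 17 and 14.** The C1–C2 and C5–C6 bonds of ring F are cut, through 20, 19 and 18. This removes a whole ring and reduces the hexamer to a pentamer plus a four-carbon unit. The mapping was checked atom by atom: the carbonyl carbon of 17 becomes the C5 hydroxyl carbon, its two alkoxy carbons become C4 and C3, its chlorine-bearing carbon becomes C2, and the tin-bearing carbon of 14 becomes C1, para to the central oxygen. The forward step needs coupling at the chlorine-bearing carbon of 17 and inward rotation of the vinyl group during ring opening.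

**17 to 16 to 15.** The C–Cl bond and then the C–H bond at the same carbon are cut, leading back to a commercial squarate. The demand is on the chlorination: 16 ionises easily with loss of an isopropyl group, so the hydroxyl must be replaced under neutral conditions, which is an improvement over an acidic chlorination.

**14 to 13 to 10 to 9.** The C–Sn and C–H bonds across the vinyl group are cut first, then the O–C(sp) bond, via 12 and 11. The hindered ring E oxygen is thereby attached to a two-carbon unit at an unhindered sp carbon instead of to an aromatic ring. The forward sequence requires tin to add at the oxygen-bearing carbon and requires lithiation at low temperature so that the ring positions between two oxygens are not metalated.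

**9 to 8 to 7 and 4.** The benzyl O–C bond is cut, then the diaryl ether bond between the ring C oxygen and the unhindered ring D carbon. This removes two rings at once, because 4 already contains rings D and E. The forward coupling joins a doubly ortho-substituted phenol to an electron-rich aryl bromide, which calls for a copper catalyst with a ligand suited to hindered phenols.

**7 to 6 to 5 and 4.** The same two cuts, benzyl O–C and the ether bond between the ring A oxygen and the unhindered ring B carbon, use 4 a second time, now as rings B and C. Using one two-ring block twice shortens the pentamer assembly by two steps compared with ring-by-ring growth.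

**4 to 1 and 3; 3 to 2 to 1.** The central ether bond of 4 is cut between the hindered oxygen of 1 and the iodine-bearing carbon of 3. The iodide is traced back through halogen exchange and benzylation to 1, so both halves come from one commercial phenol. The forward coupling must engage the C–I bond of 3 and leave both C–Br bonds, in 1 and in 4, untouched.

## Other disconnections considered

**Alternative 1:** The cut is made at twelve aryl C–OH bonds, two on each ring, each traced back to an aryl–CHO bond. The para hydroxyls of rings A and F are carried as benzyl ethers.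

- **Forward key step:** m-CPBA would convert the hexameric dodecaaldehyde A1 by twelve Baeyer–Villiger aryl migrations into the dodecaformate A2. Methanolysis and hydrogenolysis would then give the target.
- **In favour:** Each pair of formyl groups lies ortho to an ether-bearing carbon, so the ether bonds of A1 could be made by nucleophilic aromatic substitution of doubly activated aryl fluorides with unhindered phenoxides, without copper. The end-game needs no BBr3. On both points the alternative is better than the chosen plan.
- **Against:** Every ring of A1 is electron-poor, with two formyl groups and a single ortho aryloxy donor per aldehyde. Hydride migration to a carboxylic acid should therefore compete with aryl migration at each of twelve sites, and one wrong event spoils the molecule. The doubly activated aryloxy groups are also leaving groups, so phenoxide exchange could scramble the chain length during assembly.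
- **Comparison:** Structurally, neither plan builds rings A to E, and the alternative buys ring F as well. Mechanistically, the alternative needs twelve successful peracid rearrangements in one flask, against one coupling and electrocyclization whose regiochemistry is fixed by connectivity. In step count the two plans should be about equal once the fluoro dialdehyde building blocks are prepared.

**Alternative 2:** The cut removes two C–C bonds of ring B, so rings C to F and ring A are joined by building ring B between them.

- **Forward key step:** The 2-aryloxy-1,3-bis(trimethylsilyloxy)cyclohexa-1,3-diene A3 and methyl 3-(2,4,6-trimethoxyphenoxy)prop-2-ynoate A4 would undergo Diels–Alder addition. The bicyclo[2.2.2]octadiene would lose ethylene (Alder–Rickert) to give the benzoate A5. Desilylation, ester hydrolysis, decarboxylation and demethylation would follow.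
- **In favour:** Both oxygens on the new ring are attached before it is aromatic, as in the chosen plan. The regiochemistry follows from matching the nucleophilic diene terminus with the ester-bearing alkyne. The carboxyl group would end up ortho and para to hydroxyls, where decarboxylation is easy. On regiocontrol the alternative is the equal of the chosen plan.
- **Against:** The ring is built in the middle, so two advanced fragments are needed: a tetramer carrying a cyclohexane-1,3-dione on its hindered oxygen and a ring A ynol ether ester. The tetramer still requires the same copper etherifications. The push–pull alkyne is a weak dienophile, ethylene extrusion needs strong heating, the silyl enol ethers are labile, and three extra operations follow the key step.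
- **Comparison:** Mechanistically, both plans rest on pericyclic ring construction and are comparable. Structurally, the alternative makes an internal ring where the chosen plan makes the terminal one. In step count the alternative should be several steps longer.

**Alternative 3:** The cut is made at all five diaryl ether C–O bonds at once.

- **Forward key step:** Laccase and O2 would oxidise 4-(benzyloxy)-2,6-dimethoxyphenol A6 and five equivalents of syringic acid A7 to phenoxyl radicals. Oxygen-to-para-carbon coupling with loss of CO2 would give the hexamer A8, and global dealkylation would give the target.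
- **In favour:** Five bonds would form in one aqueous operation with air as oxidant, from two cheap aromatics, without halides, tin or palladium. The ortho methoxy groups block C–C coupling. In step economy and reagent hazard the alternative is clearly better than the chosen plan.
- **Against:** Nothing in the mechanism stops chain growth at six rings or forces every chain to start from A6. A distribution of oligomers is to be expected, including chains begun by A7 and products of chain redistribution, from which one homologue would have to be separated.
- **Comparison:** Structurally, both plans deliver the same permethylated backbone pattern, and the alternative makes no ring at all. Mechanistically, radical step-growth gives statistical length control, whereas the chosen plan fixes the length by construction. In step count the alternative wins by a wide margin but at the price of an uncertain separation.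

Key step: step 13

Remark on the chemistry: 16, 17 and 18 each carry one stereocentre and are used as racemates; this centre disappears in step 13, so no stereocontrol is needed anywhere.

Notation: Ar5 is the aryl group of 9 (9 = Ar5–OH), that is 4-{4-[4-(2,6-dimethoxy-4-(2,4,6-trimethoxyphenoxy)phenoxy)-2,6-dimethoxyphenoxy]-2,6-dimethoxyphenoxy}-2,6-dimethoxyphenyl, bonded through the ring E carbon that lies between two methoxy groups.

Step 1
Reactants: 1 4-bromo-2,6-dimethoxyphenol
Product: 2 2-(benzyloxy)-5-bromo-1,3-dimethoxybenzene
Conditions: BnBr, K2CO3, DMF, 60 °C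
Reagents that add atoms: benzyl bromide, BrCc1ccccc1
Why: Williamson ether synthesis; the phenoxide of 1 is alkylated on oxygen by the benzylic bromide, and the benzyl group can later be removed by hydrogenolysis without touching methyl or diaryl ethers.

Step 2
Reactants: 2 2-(benzyloxy)-5-bromo-1,3-dimethoxybenzene
Product: 3 2-(benzyloxy)-5-iodo-1,3-dimethoxybenzene
Conditions: NaI, CuI (cat.), trans-N,N'-dimethylcyclohexane-1,2-diamine (cat.), dioxane, 110 °C
Reagents that add atoms: sodium iodide, [Na+].[I-]
Why: Copper-catalysed aromatic Finkelstein reaction; exchange at an unhindered aryl bromide is driven by precipitation of NaBr, and the iodide provides the halogen discrimination needed in step 3.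

Step 3
Reactants: 1 4-bromo-2,6-dimethoxyphenol; 3 2-(benzyloxy)-5-iodo-1,3-dimethoxybenzene (slight excess)
Product: 4 2-(benzyloxy)-5-(4-bromo-2,6-dimethoxyphenoxy)-1,3-dimethoxybenzene
Conditions: CuI (cat.), picolinic acid (cat.), K3PO4, DMSO, 80 °C, argon
Reagents that add atoms: none
Why: Ullmann-type diaryl ether synthesis; the C–I bond of 3 enters the copper cycle faster than a C–Br bond, and the bromine of 1 is further deactivated because it lies para to the phenoxide oxygen. The excess of 3 and the moderate temperature should keep the bromine of 4 from reacting on.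

Step 4
Reactants: 5 2,4,6-trimethoxyphenol; 4 2-(benzyloxy)-5-(4-bromo-2,6-dimethoxyphenoxy)-1,3-dimethoxybenzene
Product: 6 2-(benzyloxy)-5-[2,6-dimethoxy-4-(2,4,6-trimethoxyphenoxy)phenoxy]-1,3-dimethoxybenzene
Conditions: CuI (cat.), picolinic acid (cat.), K3PO4, DMSO, 100 °C, argon
Reagents that add atoms: none
Why: Ullmann-type diaryl ether synthesis; CuI with picolinic acid is suited to phenols with two ortho substituents, and the bromine of 4 is flanked only by hydrogens, so the hindrance lies on the nucleophile alone.

Step 5
Reactants: 6 2-(benzyloxy)-5-[2,6-dimethoxy-4-(2,4,6-trimethoxyphenoxy)phenoxy]-1,3-dimethoxybenzene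
Product: 7 4-[2,6-dimethoxy-4-(2,4,6-trimethoxyphenoxy)phenoxy]-2,6-dimethoxyphenol
Conditions: H2 (1 atm), 10% Pd/C, EtOAc–MeOH, rt
Reagents that add atoms: none
Why: Hydrogenolysis of a benzyl aryl ether; methyl and diaryl ethers are inert, and the hindered phenol for the next coupling is set free.

Step 6
Reactants: 7 4-[2,6-dimethoxy-4-(2,4,6-trimethoxyphenoxy)phenoxy]-2,6-dimethoxyphenol; 4 2-(benzyloxy)-5-(4-bromo-2,6-dimethoxyphenoxy)-1,3-dimethoxybenzene
Product: 8 pentamer benzyl ether Ar5–O–CH2Ph
Conditions: CuI (cat.), picolinic acid (cat.), K3PO4, DMSO, 100 °C, argon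
Reagents that add atoms: none
Why: Ullmann-type diaryl ether synthesis of the same kind as step 4; the phenol of 7 has the same steric and electronic environment as that of 5, so the same catalyst should serve.

Step 7
Reactants: 8 pentamer benzyl ether Ar5–O–CH2Ph
Product: 9 pentamer phenol Ar5–OH
Conditions: H2 (1 atm), 10% Pd/C, THF–MeOH, rt
Reagents that add atoms: none
Why: Hydrogenolysis of the benzyl ether as in step 5; no other group in 8 is reducible under these conditions.

Step 8
Reactants: 9 pentamer phenol Ar5–OH
Product: 10 (E)-1,2-dichlorovinyl ether Ar5–O–C(Cl)=CHCl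
Conditions: Cl2C=CHCl, K2CO3, DMF, 70 °C
Reagents that add atoms: trichloroethylene, ClC=C(Cl)Cl
Why: Base-mediated addition of a phenoxide to dichloroacetylene, which is generated and consumed in solution and never isolated; anti addition gives the E isomer. The hindered oxygen attacks a linear sp carbon, so the two ortho methoxy groups are not expected to interfere.

Step 9
Reactants: 10 (E)-1,2-dichlorovinyl ether Ar5–O–C(Cl)=CHCl
Product: 13 pentamer ethynyl ether Ar5–O–C≡CH, via chloroethynyl ether 11 (not isolated), via lithium acetylide 12 (not isolated)
Conditions: n-BuLi (2.3 equiv), THF, −78 → −40 °C; then H2O, −78 °C → rt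
Reagents that add atoms: none
Why: Known route to aryl ethynyl ethers: vinylic deprotonation and loss of LiCl give 11, chlorine–lithium exchange gives 12, and protonation gives 13. The low temperature should prevent lithiation of the ring positions between two oxygens.

Step 10
Reactants: 13 pentamer ethynyl ether Ar5–O–C≡CH
Product: 14 tributyl[1-(Ar5-oxy)vinyl]stannane
Conditions: Bu3SnH (slow addition), Pd(PPh3)4 (cat.), THF, 0 °C → rt; neutral alumina
Reagents that add atoms: tributyltin hydride, CCCC[SnH](CCCC)CCCC
Why: Palladium-catalysed syn hydrostannation of a heteroatom-substituted terminal alkyne; the oxygen-polarised triple bond directs tin to the oxygen-bearing carbon, as is known for alkynyl ethers, ynamides and alkynyl sulfides. Purification on neutral alumina should avoid protodestannylation.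

Step 11
Reactants: 15 diisopropyl squarate
Product: 16 racemic 4-hydroxy-2,3-diisopropoxycyclobut-2-en-1-one
Conditions: LiAlH(OtBu)3, THF, −20 °C; cold aq. NH4Cl; used crude
Reagents that add atoms: none
Why: 1,2-Reduction of one ketone of the vinylogous diester by a bulky, mild aluminium hydride; the alkoxide formed is no longer activated, so reduction stops after one hydride. The new stereocentre is formed as a racemate and is lost later.

Step 12
Reactants: 16 racemic 4-hydroxy-2,3-diisopropoxycyclobut-2-en-1-one
Product: 17 racemic 4-chloro-2,3-diisopropoxycyclobut-2-en-1-one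
Conditions: Ph3P, CCl4, CH2Cl2, 0 °C → rt
Reagents that add atoms: carbon tetrachloride, ClC(Cl)(Cl)Cl
Why: Appel reaction; the alkoxyphosphonium ion is displaced by chloride at the α-keto allylic carbon under neutral conditions. With no acid present, the ionisation that would cost an isopropyl group should be suppressed; inversion is irrelevant in a racemate.

Step 13
Reactants: 17 racemic 4-chloro-2,3-diisopropoxycyclobut-2-en-1-one (slight excess); 14 tributyl[1-(Ar5-oxy)vinyl]stannane
Product: 21 hexamer phenol 5-(Ar5-oxy)-2,3-diisopropoxyphenol, via vinylcyclobutenone 18 (not isolated), via dienylketene 19 (not isolated), via cyclohexadienone 20 (not isolated)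
Conditions: PdCl2(PhCN)2 (5 mol%), tri(2-furyl)phosphine (10 mol%), dioxane, 50 °C then 100 °C, argon
Reagents that add atoms: none
Why: Stille coupling followed by electrocyclic ring expansion, the known route from 4-chlorocyclobutenones and alkenylstannanes to phenols, here with a 1-aryloxyvinylstannane as a new member of the alkenylstannane class. Zerovalent palladium, formed in the flask from the divalent palladium precatalyst PdCl2(PhCN)2, the phosphine and a little of 14, adds into the allylic, α-keto C4–Cl bond of 17; the weakly donating furylphosphine speeds transfer of the 1-aryloxyvinyl group from tin, and reductive elimination at C4 gives 18. On warming, 18 opens by four-electron conrotatory cleavage of its C1–C4 bond to the dienylketene 19, and the ketene carbon closes onto the methylene terminus in a thermal six-electron disrotatory electrocyclization that forms ring F as the cyclohexa-2,4-dienone 20; enolisation then gives the phenol 21. No new stereocentre arises and the racemic centre of 17 is erased, so nothing needs stereocontrol. The step needs coupling at C4 and not at C2 of the oxocyclobutenyl palladium intermediate, which is favoured because it keeps the conjugated dialkoxy enone. It also needs inward rotation of the vinyl group on ring opening, which is secured because opening is reversible, only the inward rotamer can cyclise, and the other substituent on C4 is hydrogen. The constitution of ring F follows from the atoms alone: the carbonyl carbon becomes C–OH, the two isopropoxy carbons stay next to it, and the aryloxy carbon ends up para to the central oxygen. The methyl ethers and diaryl ethers are inert under these neutral conditions, and the slight excess of the inexpensive 17 ensures that the valuable 14 is fully consumed.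

Step 14
Reactants: 21 hexamer phenol 5-(Ar5-oxy)-2,3-diisopropoxyphenol
Product: 22 target tetradecaphenol CNP0187343.0
Conditions: BBr3 (excess), CH2Cl2, −78 °C → rt, argon; then degassed H2O, 0 °C
Reagents that add atoms: none
Why: Lewis acid ether cleavage; boron coordinates each alkyl aryl ether oxygen and bromide removes the methyl or isopropyl group, while diaryl ether oxygens offer no sp3 carbon for attack and stay intact. The acidic, oxygen-free conditions suit the oxidation-prone polyphenol.

## Compound list

1 | 4-bromo-2,6-dimethoxyphenol | COc1cc(Br)cc(OC)c1O | starting material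
2 | 2-(benzyloxy)-5-bromo-1,3-dimethoxybenzene | COc1cc(Br)cc(OC)c1OCc1ccccc1 | intermediate
3 | 2-(benzyloxy)-5-iodo-1,3-dimethoxybenzene | COc1cc(I)cc(OC)c1OCc1ccccc1 | intermediate
4 | 2-(benzyloxy)-5-(4-bromo-2,6-dimethoxyphenoxy)-1,3-dimethoxybenzene | COc1cc(Br)cc(OC)c1Oc1cc(OC)c(OCc2ccccc2)c(OC)c1 | intermediate
5 | 2,4,6-trimethoxyphenol | COc1cc(OC)c(O)c(OC)c1 | starting material
6 | 2-(benzyloxy)-5-[2,6-dimethoxy-4-(2,4,6-trimethoxyphenoxy)phenoxy]-1,3-dimethoxybenzene (rings A to C, benzyl ether) | C(c4ccccc4)Oc1c(OC)cc(Oc2c(OC)cc(Oc3c(OC)cc(OC)cc3OC)cc2OC)cc1OC | intermediate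
7 | 4-[2,6-dimethoxy-4-(2,4,6-trimethoxyphenoxy)phenoxy]-2,6-dimethoxyphenol (rings A to C, phenol) | Oc1c(OC)cc(Oc2c(OC)cc(Oc3c(OC)cc(OC)cc3OC)cc2OC)cc1OC | intermediate
8 | pentamer benzyl ether Ar5–O–CH2Ph (rings A to E) | C(c6ccccc6)Oc1c(OC)cc(Oc2c(OC)cc(Oc3c(OC)cc(Oc4c(OC)cc(Oc5c(OC)cc(OC)cc5OC)cc4OC)cc3OC)cc2OC)cc1OC | intermediate
9 | pentamer phenol Ar5–OH | Oc1c(OC)cc(Oc2c(OC)cc(Oc3c(OC)cc(Oc4c(OC)cc(Oc5c(OC)cc(OC)cc5OC)cc4OC)cc3OC)cc2OC)cc1OC | intermediate
10 | (E)-1,2-dichlorovinyl ether Ar5–O–C(Cl)=CHCl | Cl/C=C(/Cl)Oc1c(OC)cc(Oc2c(OC)cc(Oc3c(OC)cc(Oc4c(OC)cc(Oc5c(OC)cc(OC)cc5OC)cc4OC)cc3OC)cc2OC)cc1OC | intermediate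
11 | chloroethynyl ether Ar5–O–C≡C–Cl (not isolated) | ClC#COc1c(OC)cc(Oc2c(OC)cc(Oc3c(OC)cc(Oc4c(OC)cc(Oc5c(OC)cc(OC)cc5OC)cc4OC)cc3OC)cc2OC)cc1OC | intermediate
12 | lithium acetylide Ar5–O–C≡C–Li (not isolated) | [Li]C#COc1c(OC)cc(Oc2c(OC)cc(Oc3c(OC)cc(Oc4c(OC)cc(Oc5c(OC)cc(OC)cc5OC)cc4OC)cc3OC)cc2OC)cc1OC | intermediate
13 | pentamer ethynyl ether Ar5–O–C≡CH | C#COc1c(OC)cc(Oc2c(OC)cc(Oc3c(OC)cc(Oc4c(OC)cc(Oc5c(OC)cc(OC)cc5OC)cc4OC)cc3OC)cc2OC)cc1OC | intermediate
14 | tributyl[1-(Ar5-oxy)vinyl]stannane | C=C(Oc1c(OC)cc(Oc2c(OC)cc(Oc3c(OC)cc(Oc4c(OC)cc(Oc5c(OC)cc(OC)cc5OC)cc4OC)cc3OC)cc2OC)cc1OC)[Sn](CCCC)(CCCC)CCCC | intermediate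
15 | diisopropyl squarate (3,4-diisopropoxycyclobut-3-ene-1,2-dione) | CC(C)OC1=C(OC(C)C)C(=O)C1=O | starting material
16 | racemic 4-hydroxy-2,3-diisopropoxycyclobut-2-en-1-one | CC(C)OC1=C(OC(C)C)C(=O)C1O | intermediate
17 | racemic 4-chloro-2,3-diisopropoxycyclobut-2-en-1-one | CC(C)OC1=C(OC(C)C)C(=O)C1Cl | intermediate
18 | racemic 4-[1-(Ar5-oxy)vinyl]-2,3-diisopropoxycyclobut-2-en-1-one (not isolated) | CC(C)OC6=C(OC(C)C)C(=O)C6C(=C)Oc1c(OC)cc(Oc2c(OC)cc(Oc3c(OC)cc(Oc4c(OC)cc(Oc5c(OC)cc(OC)cc5OC)cc4OC)cc3OC)cc2OC)cc1OC | intermediate
19 | 5-(Ar5-oxy)-2,3-diisopropoxyhexa-1,3,5-trien-1-one, the dienylketene with the vinyl group cis to the ketene-bearing carbon (not isolated) | C=C(Oc1c(OC)cc(Oc2c(OC)cc(Oc3c(OC)cc(Oc4c(OC)cc(Oc5c(OC)cc(OC)cc5OC)cc4OC)cc3OC)cc2OC)cc1OC)/C=C(/OC(C)C)C(OC(C)C)=C=O | intermediate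
20 | 5-(Ar5-oxy)-2,3-diisopropoxycyclohexa-2,4-dien-1-one (not isolated) | O=C6CC(Oc1c(OC)cc(Oc2c(OC)cc(Oc3c(OC)cc(Oc4c(OC)cc(Oc5c(OC)cc(OC)cc5OC)cc4OC)cc3OC)cc2OC)cc1OC)=CC(OC(C)C)=C6OC(C)C | intermediate
21 | hexamer phenol 5-(Ar5-oxy)-2,3-diisopropoxyphenol (ring F as 3,4-diisopropyl ether 5-phenol) | CC(C)Oc6cc(Oc1c(OC)cc(Oc2c(OC)cc(Oc3c(OC)cc(Oc4c(OC)cc(Oc5c(OC)cc(OC)cc5OC)cc4OC)cc3OC)cc2OC)cc1OC)cc(O)c6OC(C)C | intermediate
22 | CNP0187343.0, the tetradecahydroxy hexamer of rings A to F | Oc1cc(O)c(Oc2cc(O)c(Oc3cc(O)c(Oc4cc(O)c(Oc5cc(O)c(Oc6cc(O)c(O)c(O)c6)c(O)c5)c(O)c4)c(O)c3)c(O)c2)c(O)c1 | target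

## Step count and least certain steps

Total step count: 14. Longest linear sequence: 12 steps (steps 1 to 10, then 13 and 14); steps 11 and 12 form the short branch that joins at step 13.

**Step 13 (key step).** The most likely failure is slow transfer of the hindered, electron-rich 1-aryloxyvinyl group from tin to palladium. That would leave time for thermal decomposition of 17 and for protodestannylation of 14 by traces of acid. Intermolecular trapping of the ketene in 19 by the product phenol is a second possibility if ring closure is slow. The fallback gives up ring construction. It sets out from 9, which is coupled with 5-bromo-1,2,3-trimethoxybenzene under the CuI, picolinic acid and K3PO4 conditions of step 4 to give the hexamer tetradecamethyl ether F1. Cleavage of all fourteen methyl ethers of F1 with BBr3, as in step 14, comes back to the route at 22.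

**Step 3.** Loss of halogen discrimination is the risk. If a C–Br bond of 1 or of 4 enters the copper cycle, the chain grows beyond two rings and a mixture of oligomeric bromides results. The fallback is ring-by-ring growth with the bromide 2 as the only electrophile, so no discrimination is needed.

- It sets out from 5 and 2, which are coupled with CuI, picolinic acid and K3PO4 to the dimer benzyl ether F2.
- Hydrogenolysis gives the dimer phenol F3, and a second coupling with 2 comes back to the route at 6.
- For the second use of 4, it sets out from 7 and 2, which give the tetramer benzyl ether F4.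
- Hydrogenolysis gives the tetramer phenol F5, and coupling with 2 comes back to the route at 8.

**Step 10.** Tin may be delivered to the terminal carbon instead of the oxygen-bearing one, and the product may lose tin by protonation during purification. The fallback fixes the regiochemistry by an ionic addition. It sets out from 13, to which hydrogen iodide (generated from Me3SiCl, NaI and water in MeCN at 0 °C) adds in the Markovnikov sense, giving the 1-iodovinyl ether F6. Iodine–lithium exchange with t-BuLi at −78 °C and quenching with Bu3SnCl comes back to the route at 14.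

**Step 12.** The activated hydroxyl may ionise instead of being displaced. The resulting cation can lose an isopropyl group and collapse to a cyclobutenedione, or chloride may be delivered with allylic transposition. The fallback avoids the chloride. It sets out from 16, which is acylated with methyl chloroformate and pyridine to the methyl carbonate F7. F7 is then used as the allylic electrophile in a coupling with 14 under zerovalent palladium (Pd2(dba)3 with tri(2-furyl)phosphine, dioxane, 50 to 100 °C), which comes back to the route at 21.

**Step 14.** Cleavage of thirteen ethers may stop short at some sites, and the polyphenol may oxidise during isolation, so the product may not be separable from partly alkylated material. The fallback adds a derivatisation for purification. It sets out from 21, which is treated with BBr3 as before. The crude product is acetylated at once with Ac2O and pyridine to the tetradecaacetate F8, which can be purified by chromatography. Methanolysis with HCl in degassed MeOH under argon comes back to the route at 22.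

## Further compounds

F1 | step 13 | hexamer tetradecamethyl ether 5-(Ar5-oxy)-1,2,3-trimethoxybenzene | COc6cc(Oc1c(OC)cc(Oc2c(OC)cc(Oc3c(OC)cc(Oc4c(OC)cc(Oc5c(OC)cc(OC)cc5OC)cc4OC)cc3OC)cc2OC)cc1OC)cc(OC)c6OC
F2 | step 3 | dimer benzyl ether 2-(benzyloxy)-1,3-dimethoxy-5-(2,4,6-trimethoxyphenoxy)benzene | C(c3ccccc3)Oc1c(OC)cc(Oc2c(OC)cc(OC)cc2OC)cc1OC
F3 | step 3 | dimer phenol 2,6-dimethoxy-4-(2,4,6-trimethoxyphenoxy)phenol | Oc1c(OC)cc(Oc2c(OC)cc(OC)cc2OC)cc1OC
F4 | step 3 | tetramer benzyl ether (rings A to D) | C(c5ccccc5)Oc1c(OC)cc(Oc2c(OC)cc(Oc3c(OC)cc(Oc4c(OC)cc(OC)cc4OC)cc3OC)cc2OC)cc1OC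
F5 | step 3 | tetramer phenol (rings A to D) | Oc1c(OC)cc(Oc2c(OC)cc(Oc3c(OC)cc(Oc4c(OC)cc(OC)cc4OC)cc3OC)cc2OC)cc1OC
F6 | step 10 | 1-iodovinyl ether Ar5–O–C(I)=CH2 | C=C(I)Oc1c(OC)cc(Oc2c(OC)cc(Oc3c(OC)cc(Oc4c(OC)cc(Oc5c(OC)cc(OC)cc5OC)cc4OC)cc3OC)cc2OC)cc1OC
F7 | step 12 | racemic 2,3-diisopropoxy-4-oxocyclobut-2-en-1-yl methyl carbonate | COC(=O)OC1C(=O)C(OC(C)C)=C1OC(C)C
F8 | step 14 | tetradecaacetate of the target | CC(=O)Oc1cc(OC(C)=O)c(Oc2cc(OC(C)=O)c(Oc3cc(OC(C)=O)c(Oc4cc(OC(C)=O)c(Oc5cc(OC(C)=O)c(Oc6cc(OC(C)=O)c(OC(C)=O)c(OC(C)=O)c6)c(OC(C)=O)c5)c(OC(C)=O)c4)c(OC(C)=O)c3)c(OC(C)=O)c2)c(OC(C)=O)c1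
A1 | alternative 1 | hexameric dodecaaldehyde (each ring a 2-aryloxyisophthalaldehyde, rings A and F 4-benzyl ethers) | O=Cc1cc(OCc2ccccc2)cc(C=O)c1Oc1cc(C=O)c(Oc2cc(C=O)c(Oc3cc(C=O)c(Oc4cc(C=O)c(Oc5cc(C=O)c(OCc6ccccc6)c(C=O)c5)c(C=O)c4)c(C=O)c3)c(C=O)c2)c(C=O)c1
A2 | alternative 1 | dodecaformate of the target bis(benzyl ether) | O=COc1cc(OCc2ccccc2)cc(OC=O)c1Oc1cc(OC=O)c(Oc2cc(OC=O)c(Oc3cc(OC=O)c(Oc4cc(OC=O)c(Oc5cc(OC=O)c(OCc6ccccc6)c(OC=O)c5)c(OC=O)c4)c(OC=O)c3)c(OC=O)c2)c(OC=O)c1
A3 | alternative 2 | 2-aryloxy-1,3-bis(trimethylsilyloxy)cyclohexa-1,3-diene with aryl = permethylated rings C to F | C[Si](C)(C)OC1=C(Oc2cc(OC)c(Oc3cc(OC)c(Oc4cc(OC)c(Oc5cc(OC)c(OC)c(OC)c5)c(OC)c4)c(OC)c3)c(OC)c2)C(O[Si](C)(C)C)=CCC1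
A4 | alternative 2 | methyl 3-(2,4,6-trimethoxyphenoxy)prop-2-ynoate | COC(=O)C#COc1c(OC)cc(OC)cc1OC
A5 | alternative 2 | hexamer with ring B as a methyl bis(trimethylsilyloxy)benzoate | COC(=O)c1c(O[Si](C)(C)C)c(Oc2cc(OC)c(Oc3cc(OC)c(Oc4cc(OC)c(Oc5cc(OC)c(OC)c(OC)c5)c(OC)c4)c(OC)c3)c(OC)c2)c(O[Si](C)(C)C)cc1Oc1c(OC)cc(OC)cc1OC
A6 | alternative 3 | 4-(benzyloxy)-2,6-dimethoxyphenol | COc1cc(OCc2ccccc2)cc(OC)c1O
A7 | alternative 3 | syringic acid (4-hydroxy-3,5-dimethoxybenzoic acid) | COc1cc(C(=O)O)cc(OC)c1O
A8 | alternative 3 | hexamer with benzyl ether on ring A, twelve methyl ethers and a free phenol on ring F | COc1cc(OCc2ccccc2)cc(OC)c1Oc1cc(OC)c(Oc2cc(OC)c(Oc3cc(OC)c(Oc4cc(OC)c(Oc5cc(OC)c(O)c(OC)c5)c(OC)c4)c(OC)c3)c(OC)c2)c(OC)c1
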